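**Retrosynthetic overview**
- The three phenols are unmasked last (O-demethylation); before that both formyl groups are put on the finished carbon skeleton by ring lithiation/DMF.
- The C4 carbinol comes from MeLi addition to a C4 ketone, and C2–C3 from hydrogenation of a γ-alkylated enone.
- Key union (C1–C1′ bond): vinylogous Mukaiyama alkylation of a C15 decalin silyl dienol ether with a racemic 2,4,6-trimethoxybenzylic acetate (C13 skeleton), which ionises to an achiral cation.
- Decalin half: ring A is 3-methylcyclohexenone (asymmetric conjugate addition sets C10); ring B is closed second by a Lewis-acid ene cyclisation of an α-methylene ketone onto the side-chain alkene, followed by hydration and desaturation.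
- Aryl half: resorcinol is taken to phloroglucinol trimethyl ether by C–H borylation/oxidation, then lithiation, addition to 3-methylbutanal and acetylation.

Assumption: decalin locants are eudesmane-type (C10 angular-methyl carbon, C5 ring-fusion CH, C4 carbinol carbon, C7 carbon bearing the hydroxypropyl group, C1 carbon bearing the side chain, C1′ benzylic carbon), β is the face of the C10 methyl, and the target is read as 10β-Me, 5α-H, 4β-OH, 7β-side chain, 1α-side chain, C1′ (R).

**Route**

Step 1
Reactants: 1 3-methylcyclohex-2-en-1-one; 2 5-bromo-2-methylpent-2-ene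
Product: 5 (3S)-2-[(dimethylamino)methyl]-3-methyl-3-(4-methylpent-3-en-1-yl)cyclohexan-1-one (mixture of C2 epimers), via (4-methylpent-3-en-1-yl)magnesium bromide 3 (not isolated), via bromomagnesium enolate 4 (not isolated)
Conditions: Mg, Et2O (2 to 3); Cu(OTf)2 (3 mol%), chiral hydroxyalkyl-imidazolinium salt as NHC ligand precursor (4 mol%, enantiomer that gives the (S) centre), Et2O, 0 °C; then CH2=NMe2+ I−, THF, −30 °C to rt
Reagents that add atoms: N,N-dimethylmethyleneiminium iodide (Eschenmoser's salt), C=[N+](C)C.[I-]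
Why: Copper–NHC-catalysed asymmetric conjugate addition of the Grignard reagent sets the C10 quaternary centre under ligand control, and the regiospecific magnesium enolate is trapped at C5 in a Mannich reaction.

Step 2
Reactants: 5 (3S)-2-[(dimethylamino)methyl]-3-methyl-3-(4-methylpent-3-en-1-yl)cyclohexan-1-one
Product: 7 (S)-3-methyl-2-methylidene-3-(4-methylpent-3-en-1-yl)cyclohexan-1-one, via trimethylammonium iodide 6 (not isolated)
Conditions: MeI, Et2O, rt; then aq. NaHCO3, CH2Cl2, rt
Reagents that add atoms: none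
Why: Exhaustive N-methylation followed by E1cB (Hofmann-type) loss of trimethylamine gives the α-methylene ketone without touching C10.

Step 3
Reactants: 7 (S)-3-methyl-2-methylidene-3-(4-methylpent-3-en-1-yl)cyclohexan-1-one
Product: 8 (4aS,7S,8aS)-4a-methyl-7-(prop-1-en-2-yl)octahydronaphthalen-1(2H)-one
Conditions: Me2AlCl (1.5 equiv), CH2Cl2, −78 to 0 °C; aq. HCl work-up; then NaOMe (cat.), MeOH, rt
Reagents that add atoms: none
Why: Lewis-acid-promoted intramolecular ene (cation–olefin) cyclisation of the enone β-carbon C6 onto C7 closes ring B through a chair transition state with the developing 2-propyl cation equatorial (7β), and NaOMe equilibrates the epimerisable C5 to the trans ring fusion (5α-H).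

Step 4
Reactants: 8 (4aS,7S,8aS)-4a-methyl-7-(prop-1-en-2-yl)octahydronaphthalen-1(2H)-one
Product: 9 (4aS,7S,8aS)-7-(2-hydroxypropan-2-yl)-4a-methyloctahydronaphthalen-1(2H)-one
Conditions: Co(acac)2 (20 mol%), PhSiH3, O2 (1 atm), THF, rt
Reagents that add atoms: dioxygen, O=O
Why: Mukaiyama hydration (hydrogen-atom-transfer, Markovnikov) converts the 1,1-disubstituted alkene into the tertiary alcohol without creating a stereocentre and tolerates the ketone.

Step 5
Reactants: 9 (4aS,7S,8aS)-7-(2-hydroxypropan-2-yl)-4a-methyloctahydronaphthalen-1(2H)-one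
Product: 11 (4aR,7S,8aS)-4a-methyl-7-[2-(trimethylsilyloxy)propan-2-yl]-4a,5,6,7,8,8a-hexahydronaphthalen-1(4H)-one, via bis(trimethylsilyl) enol ether 10 (not isolated)
Conditions: LiN(iPr)2 (2.4 equiv), Me3SiCl, THF, −78 to 0 °C; then Pd(OAc)2 (1.1 equiv), MeCN, rt
Reagents that add atoms: chlorotrimethylsilane, C[Si](C)(C)Cl
Why: Kinetic enolisation at the C3 methylene (not the tertiary C5–H) and Saegusa–Ito dehydrogenation give the C2=C3 enone, while the tertiary alcohol is capped as its trimethylsilyl ether in the same operation.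

Step 6
Reactants: 11 (4aR,7S,8aS)-4a-methyl-7-[2-(trimethylsilyloxy)propan-2-yl]-4a,5,6,7,8,8a-hexahydronaphthalen-1(4H)-one
Product: 12 tert-butyl(dimethyl){[(4aR,7S,8aS)-4a-methyl-7-[2-(trimethylsilyloxy)propan-2-yl]-4a,5,6,7,8,8a-hexahydronaphthalen-1-yl]oxy}silane
Conditions: TBSOTf, Et3N, CH2Cl2, 0 °C to rt
Reagents that add atoms: tert-butyldimethylsilyl trifluoromethanesulfonate, CC(C)(C)[Si](C)(C)OS(=O)(=O)C(F)(F)F
Why: Soft enolisation removes the accessible γ-hydrogen at C1 to give the linearly conjugated silyl dienol ether (C1=C2–C3=C4–OSi), because the cross-conjugated isomer would need a tetrasubstituted ring-fusion enol ether.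

Step 7
Reactants: 13 benzene-1,3-diol (resorcinol)
Product: 14 1,3-dimethoxybenzene
Conditions: MeI, K2CO3, acetone, reflux
Reagents that add atoms: iodomethane, CI
Why: Williamson O-methylation of both phenols.

Step 8
Reactants: 14 1,3-dimethoxybenzene
Product: 15 2-(3,5-dimethoxyphenyl)-4,4,5,5-tetramethyl-1,3,2-dioxaborolane
Conditions: [Ir(OMe)(cod)]2 (1.5 mol%), 4,4′-di-tert-butyl-2,2′-bipyridine (3 mol%), B2pin2 (1 equiv), hexane, 60 °C
Reagents that add atoms: bis(pinacolato)diboron, CC1(C)OB(OC1(C)C)B1OC(C)(C)C(C)(C)O1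
Why: Sterically controlled iridium-catalysed aromatic C–H borylation occurs only at C5, the one position not flanked by a methoxy group.

Step 9
Reactants: 15 2-(3,5-dimethoxyphenyl)-4,4,5,5-tetramethyl-1,3,2-dioxaborolane
Product: 16 3,5-dimethoxyphenol
Conditions: 30% H2O2, NaOH (1 equiv), THF–H2O, 0 °C to rt
Reagents that add atoms: hydrogen peroxide, OO
Why: Oxidative 1,2-migration of the aryl boronate (boronate oxidation) installs the third ring oxygen.

Step 10
Reactants: 16 3,5-dimethoxyphenol
Product: 17 1,3,5-trimethoxybenzene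
Conditions: MeI, K2CO3, acetone, reflux
Reagents that add atoms: iodomethane, CI
Why: Williamson O-methylation.

Step 11
Reactants: 17 1,3,5-trimethoxybenzene; 18 3-methylbutanal
Product: 20 racemic 3-methyl-1-(2,4,6-trimethoxyphenyl)butan-1-ol, via 2,4,6-trimethoxyphenyllithium 19 (not isolated)
Conditions: n-BuLi, TMEDA, THF, 0 °C to rt; then 18, −78 °C; H2O
Reagents that add atoms: none
Why: Directed ortho-metalation between two methoxy groups followed by 1,2-addition to the aldehyde gives the racemic carbinol, whose stereocentre is erased later on ionisation.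

Step 12
Reactants: 20 racemic 3-methyl-1-(2,4,6-trimethoxyphenyl)butan-1-ol
Product: 21 racemic 3-methyl-1-(2,4,6-trimethoxyphenyl)butyl acetate
Conditions: Ac2O, Et3N, DMAP (cat.), CH2Cl2, 0 °C; used crude
Reagents that add atoms: acetic anhydride, CC(=O)OC(C)=O
Why: DMAP-catalysed O-acylation turns the hydroxyl into a leaving group that a mild Lewis acid can ionise.

Step 13
Reactants: 12 silyl dienol ether (as in step 6); 21 racemic 3-methyl-1-(2,4,6-trimethoxyphenyl)butyl acetate
Product: 23 (4S,4aR,7S,8aS)-7-(2-hydroxypropan-2-yl)-4a-methyl-4-[(1R)-3-methyl-1-(2,4,6-trimethoxyphenyl)butyl]-4a,5,6,7,8,8a-hexahydronaphthalen-1(4H)-one, via C11 trimethylsilyl ether 22 (not isolated)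
Conditions: ZnBr2 (20 mol%), CH2Cl2, −40 to 0 °C, slow addition of 21 (1.5 equiv); then 1 M HCl, THF, 0 °C
Reagents that add atoms: none
Why: Lewis-acid vinylogous Mukaiyama (SN1) alkylation. The achiral 2,4,6-trimethoxybenzylic cation attacks the γ-carbon C1 from the α face, anti to the axial C10 methyl. The open transition state with the aryl group anti to the C1–C10 bond and the benzylic hydrogen over ring A gives the (R) benzylic centre, and the bulky silyloxy group disfavours attack at C3.

Step 14
Reactants: 23 γ-alkylated enone (as in step 13)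
Product: 24 (4S,4aR,7S,8aS)-7-(2-hydroxypropan-2-yl)-4a-methyl-4-[(1R)-3-methyl-1-(2,4,6-trimethoxyphenyl)butyl]octahydronaphthalen-1(2H)-one
Conditions: H2 (1 atm), 10% Pd/C, EtOAc, rt
Reagents that add atoms: none
Why: Heterogeneous catalytic hydrogenation saturates the enone C2=C3 bond; no stereocentre is formed and the ketone, arene and benzylic C–C bond are untouched.

Step 15
Reactants: 24 saturated ketone (as in step 14)
Product: 25 (1R,4S,4aR,7S,8aS)-7-(2-hydroxypropan-2-yl)-1,4a-dimethyl-4-[(1R)-3-methyl-1-(2,4,6-trimethoxyphenyl)butyl]decahydronaphthalen-1-ol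
Conditions: MeLi (4 equiv), Et2O–THF, −78 to 0 °C; H2O
Reagents that add atoms: methyllithium, [Li]C
Why: 1,2-Addition of methyllithium to the C4 ketone takes the equatorial (α-face) trajectory, because axial attack is blocked by the 1,3-diaxial C10 methyl, giving the 4α-methyl/4β-hydroxy (R) carbinol.

Step 16
Reactants: 25 diol (as in step 15)
Product: 27 5-{(1R)-1-[(1S,4R,4aS,6S,8aR)-4-hydroxy-6-(2-hydroxypropan-2-yl)-4,8a-dimethyldecahydronaphthalen-1-yl]-3-methylbutyl}-2,4,6-trimethoxybenzene-1,3-dicarbaldehyde, via lithium hemiaminalate 26 (not isolated)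
Conditions: n-BuLi (3.3 equiv), TMEDA, THF, 0 °C to rt; DMF (1.1 equiv), −78 to 0 °C; then n-BuLi (1.5 equiv), TMEDA, 0 °C; DMF (3 equiv); aq. HCl to pH 3
Reagents that add atoms: N,N-dimethylformamide, CN(C)C=O
Why: Two successive directed ortho-metalation/formylation cycles at the ring positions flanked by two methoxy groups; the tertiary alcohols ride through as lithium alkoxides and the first formyl group is masked in situ as its lithium hemiaminalate.

Step 17
Reactants: 27 dialdehyde trimethyl ether (as in step 16)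
Product: 28 2,4,6-trihydroxy-5-{(1R)-1-[(1S,4R,4aS,6S,8aR)-4-hydroxy-6-(2-hydroxypropan-2-yl)-4,8a-dimethyldecahydronaphthalen-1-yl]-3-methylbutyl}benzene-1,3-dicarbaldehyde (target)
Conditions: LiSC6H4Me-4 (10 equiv), HMPA, 110 °C; then aq. HCl to pH 3
Reagents that add atoms: none
Why: SN2 O-demethylation by thiolate at the three methyl ethers activated by ortho formyl groups proceeds under basic conditions that spare the tertiary alcohols, the aldehydes and all stereocentres.

**Compound list**

1 | 3-methylcyclohex-2-en-1-one | CC1=CC(=O)CCC1 | starting material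
2 | 5-bromo-2-methylpent-2-ene | CC(C)=CCCBr | starting material
3 | (4-methylpent-3-en-1-yl)magnesium bromide | CC(C)=CCC[Mg]Br | intermediate (not isolated)
4 | bromomagnesium enolate of (S)-3-methyl-3-(4-methylpent-3-en-1-yl)cyclohexanone (C4–O, C4=C5) | CC(C)=CCC[C@]1(C)CCCC(O[Mg]Br)=C1 | intermediate (not isolated)
5 | (3S)-2-[(dimethylamino)methyl]-3-methyl-3-(4-methylpent-3-en-1-yl)cyclohexan-1-one, C2 epimers | CN(C)CC1C(=O)CCC[C@@]1(C)CCC=C(C)C | intermediate
6 | N,N,N-trimethyl ammonium iodide of 5 | C[N+](C)(C)CC1C(=O)CCC[C@@]1(C)CCC=C(C)C.[I-] | intermediate (not isolated)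
7 | (S)-3-methyl-2-methylidene-3-(4-methylpent-3-en-1-yl)cyclohexan-1-one | C=C1C(=O)CCC[C@@]1(C)CCC=C(C)C | intermediate
8 | (4aS,7S,8aS)-4a-methyl-7-(prop-1-en-2-yl)octahydronaphthalen-1(2H)-one (trans-fused, 7β-isopropenyl) | C1CCC(=O)[C@H]2C[C@@H](C(C)=C)CC[C@]12C | intermediate
9 | (4aS,7S,8aS)-7-(2-hydroxypropan-2-yl)-4a-methyloctahydronaphthalen-1(2H)-one | C1CCC(=O)[C@H]2C[C@@H](C(C)(C)O)CC[C@]12C | intermediate
10 | bis(trimethylsilyl) derivative of 9 (C3=C4 silyl enol ether and C11 silyl ether) | C1CC=C(O[Si](C)(C)C)[C@H]2C[C@@H](C(C)(C)O[Si](C)(C)C)CC[C@]12C | intermediate (not isolated)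
11 | (4aR,7S,8aS)-4a-methyl-7-[2-(trimethylsilyloxy)propan-2-yl]-4a,5,6,7,8,8a-hexahydronaphthalen-1(4H)-one | C1C=CC(=O)[C@H]2C[C@@H](C(C)(C)O[Si](C)(C)C)CC[C@]12C | intermediate
12 | tert-butyl(dimethyl)silyl dienol ether of 11 (C1=C2–C3=C4–OTBS, trans-fused) | C1=CC=C(O[Si](C)(C)C(C)(C)C)[C@H]2C[C@@H](C(C)(C)O[Si](C)(C)C)CC[C@]12C | intermediate
13 | benzene-1,3-diol (resorcinol) | Oc1cccc(O)c1 | starting material
14 | 1,3-dimethoxybenzene | COc1cccc(OC)c1 | intermediate
15 | 2-(3,5-dimethoxyphenyl)-4,4,5,5-tetramethyl-1,3,2-dioxaborolane | COc1cc(OC)cc(c1)B1OC(C)(C)C(C)(C)O1 | intermediate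
16 | 3,5-dimethoxyphenol | COc1cc(O)cc(OC)c1 | intermediate
17 | 1,3,5-trimethoxybenzene | COc1cc(OC)cc(OC)c1 | intermediate
18 | 3-methylbutanal | CC(C)CC=O | starting material
19 | 2,4,6-trimethoxyphenyllithium | [Li]c1c(OC)cc(OC)cc1OC | intermediate (not isolated)
20 | racemic 3-methyl-1-(2,4,6-trimethoxyphenyl)butan-1-ol | CC(C)CC(O)c1c(OC)cc(OC)cc1OC | intermediate
21 | racemic 3-methyl-1-(2,4,6-trimethoxyphenyl)butyl acetate | CC(C)CC(OC(C)=O)c1c(OC)cc(OC)cc1OC | intermediate
22 | C11 trimethylsilyl ether of 23 | CC(C)C[C@@H](c1c(OC)cc(OC)cc1OC)[C@@H]1C=CC(=O)[C@H]2C[C@@H](C(C)(C)O[Si](C)(C)C)CC[C@]12C | intermediate (not isolated)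
23 | (4S,4aR,7S,8aS)-7-(2-hydroxypropan-2-yl)-4a-methyl-4-[(1R)-3-methyl-1-(2,4,6-trimethoxyphenyl)butyl]-4a,5,6,7,8,8a-hexahydronaphthalen-1(4H)-one | CC(C)C[C@@H](c1c(OC)cc(OC)cc1OC)[C@@H]1C=CC(=O)[C@H]2C[C@@H](C(C)(C)O)CC[C@]12C | intermediate
24 | (4S,4aR,7S,8aS)-7-(2-hydroxypropan-2-yl)-4a-methyl-4-[(1R)-3-methyl-1-(2,4,6-trimethoxyphenyl)butyl]octahydronaphthalen-1(2H)-one | CC(C)C[C@@H](c1c(OC)cc(OC)cc1OC)[C@@H]1CCC(=O)[C@H]2C[C@@H](C(C)(C)O)CC[C@]12C | intermediate
25 | (1R,4S,4aR,7S,8aS)-7-(2-hydroxypropan-2-yl)-1,4a-dimethyl-4-[(1R)-3-methyl-1-(2,4,6-trimethoxyphenyl)butyl]decahydronaphthalen-1-ol | CC(C)C[C@@H](c1c(OC)cc(OC)cc1OC)[C@@H]1CC[C@@](C)(O)[C@H]2C[C@@H](C(C)(C)O)CC[C@]12C | intermediate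
26 | trilithium salt: mono-adduct of lithiated 25 with DMF (aryl CH(OLi)NMe2, both carbinols as lithium alkoxides) | CC(C)C[C@@H](c1c(OC)c(C(O[Li])N(C)C)c(OC)cc1OC)[C@@H]1CC[C@@](C)(O[Li])[C@H]2C[C@@H](C(C)(C)O[Li])CC[C@]12C | intermediate (not isolated)
27 | 5-{(1R)-1-[(1S,4R,4aS,6S,8aR)-4-hydroxy-6-(2-hydroxypropan-2-yl)-4,8a-dimethyldecahydronaphthalen-1-yl]-3-methylbutyl}-2,4,6-trimethoxybenzene-1,3-dicarbaldehyde | CC(C)C[C@@H](c1c(OC)c(C=O)c(OC)c(C=O)c1OC)[C@@H]1CC[C@@](C)(O)[C@H]2C[C@@H](C(C)(C)O)CC[C@]12C | intermediate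
28 | 2,4,6-trihydroxy-5-{(1R)-1-[(1S,4R,4aS,6S,8aR)-4-hydroxy-6-(2-hydroxypropan-2-yl)-4,8a-dimethyldecahydronaphthalen-1-yl]-3-methylbutyl}benzene-1,3-dicarbaldehyde | CC(C)C[C@@H](c1c(O)c(C=O)c(O)c(C=O)c1O)[C@@H]1CC[C@@](C)(O)[C@H]2C[C@@H](C(C)(C)O)CC[C@]12C | target

**Totals and risks**

Total step count: 17. Longest linear sequence: 11 steps (steps 1–6 then 13–17; the aryl branch, steps 7–12 then 13–17, is equally long).

Step 13 is the most likely to fail. The bulky secondary cation must attack the γ-carbon C1 next to the quaternary C10 rather than C3, the benzylic configuration rests on a transition-state argument, and the cation can also eliminate or alkylate another electron-rich ring.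

Step 3 is the next risk. The zwitterion from the Lewis-acid cyclisation can collapse to a cyclobutane, lose the C7 proton to give the isopropylidene isomer, or the enone can polymerise. The fallback sets out from 7 and returns at 9, bypassing 8 and step 4. SnCl4 in CH2Cl2 at −78 °C effects the same ring-B closure as a cation–olefin cyclisation terminated by chloride, giving the tertiary chloride F1 after NaOMe equilibration of C5. Silver-assisted solvolysis (AgNO3, aqueous acetone) converts it into the tertiary alcohol 9.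

Step 16 is the third risk. The second lithiation has to occur on an arene that already carries a lithium hemiaminalate and two alkoxides, so mono-formylated material or addition of n-BuLi to the masked aldehyde may result. The fallback sets out from 25 and returns at 27. Electrophilic dibromination (N-bromosuccinimide, 2.1 equiv, MeCN, 0 °C) of the two free ring positions gives the 3,5-dibromo-2,4,6-trimethoxyphenyl diol F2. Double bromine–lithium exchange with excess t-BuLi in THF at −78 °C followed by DMF and acidic work-up delivers 27.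

**Further compounds**

F1 | step 3 | (4aS,7S,8aS)-7-(2-chloropropan-2-yl)-4a-methyloctahydronaphthalen-1(2H)-one | C1CCC(=O)[C@H]2C[C@@H](C(C)(C)Cl)CC[C@]12C
F2 | step 16 | 3,5-dibromo analogue of 25 (3,5-dibromo-2,4,6-trimethoxyphenyl diol) | CC(C)C[C@@H](c1c(OC)c(Br)c(OC)c(Br)c1OC)[C@@H]1CC[C@@](C)(O)[C@H]2C[C@@H](C(C)(C)O)CC[C@]12C
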